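**Retrosynthetic overview**
1. Target 23 ← acetylation of 2β-hydroxy acid 21 ← α-face hydride reduction and saponification of keto ester 19 (methyl 2-oxolabda-8(17),13Z-dien-15-oate).
2. 19 ← one-operation bicyclization of the acyclic enone–allylsilane 17: the O-silylated enone is attacked at C-4 by the 5(10)-alkene (ring A forms first), the C-10 cation by the allylsilane (ring B forms second), leaving the 8(17)-methylene.
3. 17 ← dithiane hydrolysis of 16 ← Z-selective γ-allylation of the copper dienolate of methyl 3-methylbut-2-enoate with bromide 12.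
4. 12 ← alkoxide-directed allylic lithiation/silylation of 8 ← dithiane (acyl anion) alkylation with 8-bromogeranyl acetate 3 ← SeO2 oxidation of geranyl acetate 1; dithiane 5 from 3-methylbut-2-enal 4.

Assumption: bicyclic compounds carry labdane numbering; which enantiomer of the chiral acid in step 9 gives the (5S,9S,10S) series is not predictable and is fixed by one trial, the mirror-image acid being used otherwise.

**Step 1**
Reactants: 1 geranyl acetate
Product: 2 (2E,6E)-8-hydroxy-3,7-dimethylocta-2,6-dien-1-yl acetate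
Conditions: SeO2 (0.3 equiv), t-BuOOH (3 equiv), salicylic acid (cat.), CH2Cl2, rt
Reagents that add atoms: selenium dioxide SeO2, O=[Se]=O (catalytic oxygen carrier); tert-butyl hydroperoxide, CC(C)(C)OO (terminal oxygen source)
Why: Sharpless–Umbreit allylic oxidation (ene reaction then [2,3]-shift) attacks the most electron-rich terminal alkene and hydroxylates only its E-methyl group, which fixes the E geometry of the future 5(10)-alkene.

**Step 2**
Reactants: 2 (2E,6E)-8-hydroxy-3,7-dimethylocta-2,6-dien-1-yl acetate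
Product: 3 (2E,6E)-8-bromo-3,7-dimethylocta-2,6-dien-1-yl acetate
Conditions: CBr4, PPh3, CH2Cl2, 0 °C
Reagents that add atoms: carbon tetrabromide, BrC(Br)(Br)Br
Why: Appel bromination converts the primary allylic alcohol by SN2 under neutral conditions, without allylic transposition and without touching the acetate.

**Step 3**
Reactants: 4 3-methylbut-2-enal
Product: 5 2-(2-methylprop-1-en-1-yl)-1,3-dithiane
Conditions: HS(CH2)3SH, BF3·OEt2 (cat.), CH2Cl2, –20 → 0 °C
Reagents that add atoms: propane-1,3-dithiol, SCCCS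
Why: Lewis-acid dithioacetalization (Corey–Seebach dithiane formation) occurs at the carbonyl because conjugate thiol addition to the β,β-disubstituted enal is slow.

**Step 4**
Reactants: 5 2-(2-methylprop-1-en-1-yl)-1,3-dithiane; 3 (2E,6E)-8-bromo-3,7-dimethylocta-2,6-dien-1-yl acetate
Product: 8 (2E,6E)-3,7-dimethyl-8-[2-(2-methylprop-1-en-1-yl)-1,3-dithian-2-yl]octa-2,6-dien-1-ol, via lithiated dithiane 6 (not isolated), via dithiane acetate 7 (not isolated)
Conditions: n-BuLi, THF, –78 → –25 °C; 3, –78 °C; then K2CO3 (cat.), MeOH, 0 °C → rt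
Reagents that add atoms: none
Why: Corey–Seebach umpolung alkylation: the 2-alkenyl dithiane anion attacks the allylic bromide by SN2 at its dithiane carbon (the γ-carbon is blocked by two methyl groups) faster than it attacks the acetate at –78 °C, and base-catalysed methanolysis then frees the allylic alcohol in the same flask.

**Step 5**
Reactants: 8 (2E,6E)-3,7-dimethyl-8-[2-(2-methylprop-1-en-1-yl)-1,3-dithian-2-yl]octa-2,6-dien-1-ol
Product: 11 (2Z,6E)-7-methyl-8-[2-(2-methylprop-1-en-1-yl)-1,3-dithian-2-yl]-3-[(trimethylsilyl)methyl]octa-2,6-dien-1-ol, via dilithio dianion 9 (not isolated), via bis-silyl ether 10 (not isolated)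
Conditions: n-BuLi (2.4 equiv), TMEDA, Et2O–hexane, 0 °C → rt; Me3SiCl, –78 °C → rt; then K2CO3 (cat.), MeOH, 0 °C
Reagents that add atoms: chlorotrimethylsilane, C[Si](C)(C)Cl
Why: Alkoxide-directed allylic lithiation (Trost/Cardillo dianion chemistry) removes a proton only from the methyl group cis to CH2OLi, and the chelated allyllithium is silylated at its CH2 terminus, so the CH2SiMe3 group ends cis to C-1 with the chain geometry unchanged; the 2,2-disubstituted dithiane has no acidic hydrogen.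

**Step 6**
Reactants: 11 (2Z,6E)-7-methyl-8-[2-(2-methylprop-1-en-1-yl)-1,3-dithian-2-yl]-3-[(trimethylsilyl)methyl]octa-2,6-dien-1-ol
Product: 12 2-[(2E,6Z)-8-bromo-2-methyl-6-[(trimethylsilyl)methyl]octa-2,6-dien-1-yl]-2-(2-methylprop-1-en-1-yl)-1,3-dithiane
Conditions: CBr4, PPh3, CH2Cl2, –30 °C; used at once
Reagents that add atoms: carbon tetrabromide, BrC(Br)(Br)Br
Why: Appel bromination is acid-free and SN2, so the allylsilane is neither protodesilylated nor transposed and the alkene geometry is kept.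

**Step 7**
Reactants: 12 2-[(2E,6Z)-8-bromo-2-methyl-6-[(trimethylsilyl)methyl]octa-2,6-dien-1-yl]-2-(2-methylprop-1-en-1-yl)-1,3-dithiane; 13 methyl 3-methylbut-2-enoate
Product: 16 methyl (2Z,6Z,10E)-3,11-dimethyl-12-[2-(2-methylprop-1-en-1-yl)-1,3-dithian-2-yl]-7-[(trimethylsilyl)methyl]dodeca-2,6,10-trienoate, via lithium dienolate 14 (not isolated), via copper dienolate 15 (not isolated)
Conditions: 13, LiN(i-Pr)2, THF–DMPU, –78 °C; CuI, –78 °C; 12, –78 → –20 °C
Reagents that add atoms: none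
Why: Vinylogous (γ) allylation of a copper dienolate (Katzenellenbogen-type): copper shifts attack from the α- to the γ-carbon, SN2 at the primary allylic bromide keeps the allylsilane geometry, and the cisoid metal-bridged dienolate places the new chain cis to the ester, giving the 2Z (labdane 13Z) enoate.

**Step 8**
Reactants: 16 methyl (2Z,6Z,10E)-3,11-dimethyl-12-[2-(2-methylprop-1-en-1-yl)-1,3-dithian-2-yl]-7-[(trimethylsilyl)methyl]dodeca-2,6,10-trienoate
Product: 17 methyl (2Z,6Z,10E)-3,11,15-trimethyl-13-oxo-7-[(trimethylsilyl)methyl]hexadeca-2,6,10,14-tetraenoate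
Conditions: MeI (excess), CaCO3, MeCN–H2O (9:1), 40 °C, dark
Reagents that add atoms: water, O
Why: Alkylative dithiane hydrolysis (S-methylation, then displacement of the sulfonium by water) runs under CaCO3 buffering, so the allylsilane survives and the skipped β,γ-alkene of the new enone is not moved into conjugation.

**Step 9**
Reactants: 17 methyl (2Z,6Z,10E)-3,11,15-trimethyl-13-oxo-7-[(trimethylsilyl)methyl]hexadeca-2,6,10,14-tetraenoate
Product: 19 methyl 2-oxolabda-8(17),13Z-dien-15-oate (trans-decalin; 5α-H/9α-H/10β-CH3), via silyl enol ether 18 (not isolated)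
Conditions: (S,S)-IDPi acid (BINOL-derived imidodiphosphorimidate, N-triflyl core, 3,3'-aryl groups; 5 mol %) pre-silylated with methallyltrimethylsilane (10 mol %), CH2Cl2, –60 °C, slow addition of 17 (0.01 M); then Et3N, K2CO3 (cat.), MeOH, 0 °C
Reagents that add atoms: none
Why: Proposed new method: silyl transfer from the Me3Si–IDPi ion pair to the enone oxygen gives a 2-silyloxyallyl cation inside the chiral anion, whose gem-dimethyl terminus (C-4) is attacked 6-endo by the E 5(10)-alkene and whose resulting C-10 cation is trapped by the allylsilane through a chair–chair, anti-addition (Stork–Eschenmoser) array that fixes 5α-H, 10β-CH3 and 9α-H (side chain equatorial) relative to one another while the anion shields one face of the cation and so sets the absolute configuration; collapse of the β-silyl cation leaves the 8(17)-methylene and returns Me3Si+ to the anion for turnover; the closest known reactions are IDPi–silylium-catalysed Hosomi–Sakurai and Mukaiyama–Michael additions, allylsilane-terminated cationic polyene bicyclizations, and Lewis-acid enone-initiated cation–olefin cyclizations such as the cyclialkylation to 4,4-dimethyl-2-tetralones.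

**Step 10**
Reactants: 19 methyl 2-oxolabda-8(17),13Z-dien-15-oate
Product: 21 2β-hydroxylabda-8(17),13Z-dien-15-oic acid, via hydroxy ester 20 (not isolated)
Conditions: NaBH4, MeOH–THF, 0 °C; then LiOH, H2O, 50 °C; 1 M HCl to pH 3, 0 °C
Reagents that add atoms: lithium hydroxide LiOH, [Li+].[OH-]
Why: Substrate-controlled borohydride reduction: the β-face of the C-2 carbonyl is blocked by the syn-axial 4β- and 10β-methyl groups (as at C-11 of 11-oxo steroids), so hydride enters from the α-face and gives the axial 2β-alcohol (2R) without touching the enoate; hydroxide then saponifies the methyl ester with the 13Z geometry kept.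

**Step 11**
Reactants: 21 2β-hydroxylabda-8(17),13Z-dien-15-oic acid
Product: 23 2β-acetoxylabda-8(17),13Z-dien-15-oic acid (2R,5S,9S,10S; target), via mixed anhydride 22 (not isolated)
Conditions: Ac2O (3 equiv), pyridine, DMAP (cat.), CH2Cl2, 35 °C; then H2O, THF, rt; pH 4
Reagents that add atoms: acetic anhydride, CC(=O)OC(C)=O
Why: DMAP-catalysed acylation esterifies the hindered axial alcohol with retention at C-2, and the mixed carboxylic–acetic anhydride formed at C-15 is hydrolysed by water at its less hindered acetyl carbonyl, returning the free acid.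

**Compound list**
1 | geranyl acetate, (2E)-3,7-dimethylocta-2,6-dien-1-yl acetate | CC(=O)OC/C=C(C)/CCC=C(C)C | starting material
2 | (2E,6E)-8-hydroxy-3,7-dimethylocta-2,6-dien-1-yl acetate | CC(=O)OC/C=C(C)/CC/C=C(C)/CO | intermediate
3 | (2E,6E)-8-bromo-3,7-dimethylocta-2,6-dien-1-yl acetate | CC(=O)OC/C=C(C)/CC/C=C(C)/CBr | intermediate
4 | 3-methylbut-2-enal | CC(C)=CC=O | starting material
5 | 2-(2-methylprop-1-en-1-yl)-1,3-dithiane | CC(C)=CC1SCCCS1 | intermediate
6 | 2-lithio-2-(2-methylprop-1-en-1-yl)-1,3-dithiane | [Li]C1(C=C(C)C)SCCCS1 | intermediate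
7 | (2E,6E)-3,7-dimethyl-8-[2-(2-methylprop-1-en-1-yl)-1,3-dithian-2-yl]octa-2,6-dien-1-yl acetate | CC(=O)OC/C=C(C)/CC/C=C(C)/CC1(C=C(C)C)SCCCS1 | intermediate
8 | (2E,6E)-3,7-dimethyl-8-[2-(2-methylprop-1-en-1-yl)-1,3-dithian-2-yl]octa-2,6-dien-1-ol | OC/C=C(C)/CC/C=C(C)/CC1(C=C(C)C)SCCCS1 | intermediate
9 | O,C-dilithio derivative of 8 (lithium alkoxide, lithium on the 3-methyl carbon) | [Li]OC/C=C(C[Li])/CC/C=C(C)/CC1(C=C(C)C)SCCCS1 | intermediate
10 | trimethylsilyl ether of 11 (O- and C-silylated) | C[Si](C)(C)OC/C=C(C[Si](C)(C)C)/CC/C=C(C)/CC1(C=C(C)C)SCCCS1 | intermediate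
11 | (2Z,6E)-7-methyl-8-[2-(2-methylprop-1-en-1-yl)-1,3-dithian-2-yl]-3-[(trimethylsilyl)methyl]octa-2,6-dien-1-ol | OC/C=C(C[Si](C)(C)C)/CC/C=C(C)/CC1(C=C(C)C)SCCCS1 | intermediate
12 | 2-[(2E,6Z)-8-bromo-2-methyl-6-[(trimethylsilyl)methyl]octa-2,6-dien-1-yl]-2-(2-methylprop-1-en-1-yl)-1,3-dithiane | BrC/C=C(C[Si](C)(C)C)/CC/C=C(C)/CC1(C=C(C)C)SCCCS1 | intermediate
13 | methyl 3-methylbut-2-enoate | COC(=O)C=C(C)C | starting material
14 | lithium dienolate of 13 (lithium 1-methoxy-3-methylbuta-1,3-dien-1-olate) | COC(O[Li])=CC(C)=C | intermediate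
15 | copper dienolate of 13 (monovalent copper, drawn O-bound) | COC(O[Cu])=CC(C)=C | intermediate
16 | methyl (2Z,6Z,10E)-3,11-dimethyl-12-[2-(2-methylprop-1-en-1-yl)-1,3-dithian-2-yl]-7-[(trimethylsilyl)methyl]dodeca-2,6,10-trienoate | COC(=O)/C=C(C)\CC/C=C(C[Si](C)(C)C)/CC/C=C(C)/CC1(C=C(C)C)SCCCS1 | intermediate
17 | methyl (2Z,6Z,10E)-3,11,15-trimethyl-13-oxo-7-[(trimethylsilyl)methyl]hexadeca-2,6,10,14-tetraenoate | COC(=O)/C=C(C)\CC/C=C(C[Si](C)(C)C)/CC/C=C(C)/CC(=O)C=C(C)C | intermediate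
18 | methyl 2-(trimethylsilyloxy)labda-2,8(17),13Z-trien-15-oate (5α-H, 9α-H, 10β-CH3) | C=C1CC[C@H]2C(C)(C)C=C(O[Si](C)(C)C)C[C@]2(C)[C@H]1CC/C(C)=C\C(=O)OC | intermediate
19 | methyl 2-oxolabda-8(17),13Z-dien-15-oate (5α-H, 9α-H, 10β-CH3) | C=C1CC[C@H]2C(C)(C)CC(=O)C[C@]2(C)[C@H]1CC/C(C)=C\C(=O)OC | intermediate
20 | methyl 2β-hydroxylabda-8(17),13Z-dien-15-oate | C=C1CC[C@H]2C(C)(C)C[C@@H](O)C[C@]2(C)[C@H]1CC/C(C)=C\C(=O)OC | intermediate
21 | 2β-hydroxylabda-8(17),13Z-dien-15-oic acid | C=C1CC[C@H]2C(C)(C)C[C@@H](O)C[C@]2(C)[C@H]1CC/C(C)=C\C(=O)O | intermediate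
22 | acetic 2β-acetoxylabda-8(17),13Z-dien-15-oic anhydride | C=C1CC[C@H]2C(C)(C)C[C@@H](OC(C)=O)C[C@]2(C)[C@H]1CC/C(C)=C\C(=O)OC(C)=O | intermediate
23 | (2R,5S,9S,10S)-2β-acetoxylabda-8(17),13Z-dien-15-oic acid | C=C1CC[C@H]2C(C)(C)C[C@@H](OC(C)=O)C[C@]2(C)[C@H]1CC/C(C)=C\C(=O)O | target

**Step count**
Total: 11 steps. Longest linear sequence: 10 steps (1, 2, 4, 5, 6, 7, 8, 9, 10, 11, from geranyl acetate); step 3 is a one-step side branch.

**Steps most likely to fail**

Step 9 (the catalytic asymmetric bicyclization is untested; the enone may isomerize or the enantioselectivity may be low). The fallback moves absolute control from the catalyst to a resolution. It sets out from 17. Tf2NH (5 mol %) and allyltrimethylsilane (10 mol %) give the achiral silylium catalyst Me3SiNTf2 in CH2Cl2 at –78 °C, which runs the same cascade to racemic methyl 2-(trimethylsilyloxy)labda-2,8(17),13Z-trien-15-oate F1. K2CO3 in MeOH then releases racemic methyl 2-oxolabda-8(17),13Z-dien-15-oate F2. The enantiomers of F2 are separated by preparative chromatography on a chiral stationary phase (amylose tris(3,5-dimethylphenylcarbamate)); the 5α-H, 9α-H, 10β-CH3 enantiomer is 19, where the fallback comes back to the route.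

Step 5 (n-BuLi/TMEDA may attack the dithiane or metalate unselectively). The fallback introduces silicon before the dithiane. It sets out from 2. TBSCl and imidazole give (2E,6E)-8-[(tert-butyldimethylsilyl)oxy]-3,7-dimethylocta-2,6-dien-1-yl acetate F3, and K2CO3 in MeOH gives (2E,6E)-8-[(tert-butyldimethylsilyl)oxy]-3,7-dimethylocta-2,6-dien-1-ol F4. n-BuLi/TMEDA forms the O,C-dilithio derivative of this alcohol F5, Me3SiCl gives the O,C-bis(trimethylsilyl) compound F6, and methanolysis gives (2Z,6E)-8-[(tert-butyldimethylsilyl)oxy]-7-methyl-3-[(trimethylsilyl)methyl]octa-2,6-dien-1-ol F7, with no thioacetal present during the lithiation. CBr4/PPh3 gives the allylic bromide tert-butyl{[(2E,6Z)-8-bromo-2-methyl-6-[(trimethylsilyl)methyl]octa-2,6-dien-1-yl]oxy}dimethylsilane F8. Copper dienolate 15 converts it into methyl (2Z,6Z,10E)-12-[(tert-butyldimethylsilyl)oxy]-3,11-dimethyl-7-[(trimethylsilyl)methyl]dodeca-2,6,10-trienoate F9. Bu4NF buffered with AcOH gives methyl (2Z,6Z,10E)-12-hydroxy-3,11-dimethyl-7-[(trimethylsilyl)methyl]dodeca-2,6,10-trienoate F10, and CBr4/PPh3 gives methyl (2Z,6Z,10E)-12-bromo-3,11-dimethyl-7-[(trimethylsilyl)methyl]dodeca-2,6,10-trienoate F11. Alkylation of lithiated dithiane 6 with F11 at –78 °C (allylic bromide faster than ester) gives 16, where the fallback comes back to the route.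

Step 7 (the copper dienolate may couple at the α-carbon or give the 2E ester). The fallback builds the Z-enoate by carbocupration instead. It sets out from 12. 1-(Trimethylsilyl)propyne, lithiated with n-BuLi, alkylates 12 to trimethyl{(5Z,9E)-10-methyl-11-[2-(2-methylprop-1-en-1-yl)-1,3-dithian-2-yl]-6-[(trimethylsilyl)methyl]undeca-5,9-dien-1-yn-1-yl}silane F12. K2CO3 in MeOH removes only the alkynyl silyl group and gives the terminal alkyne 2-{(2E,6Z)-2-methyl-6-[(trimethylsilyl)methyl]undeca-2,6-dien-10-yn-1-yl}-2-(2-methylprop-1-en-1-yl)-1,3-dithiane F13. n-BuLi gives its lithium acetylide F14, and ClCO2Me gives methyl (6Z,10E)-11-methyl-12-[2-(2-methylprop-1-en-1-yl)-1,3-dithian-2-yl]-7-[(trimethylsilyl)methyl]dodeca-6,10-dien-2-ynoate F15. Me2CuLi in THF at –78 °C adds methyl and copper syn across the triple bond, and protonation at –78 °C gives 16 with the chain cis to the ester, where the fallback comes back to the route.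

**Further compounds**
F1 | step 9 | racemic methyl 2-(trimethylsilyloxy)labda-2,8(17),13Z-trien-15-oate (racemate; one enantiomer drawn) | C=C1CC[C@H]2C(C)(C)C=C(O[Si](C)(C)C)C[C@]2(C)[C@H]1CC/C(C)=C\C(=O)OC
F2 | step 9 | racemic methyl 2-oxolabda-8(17),13Z-dien-15-oate (racemate; one enantiomer drawn) | C=C1CC[C@H]2C(C)(C)CC(=O)C[C@]2(C)[C@H]1CC/C(C)=C\C(=O)OC
F3 | step 5 | (2E,6E)-8-[(tert-butyldimethylsilyl)oxy]-3,7-dimethylocta-2,6-dien-1-yl acetate | CC(=O)OC/C=C(C)/CC/C=C(C)/CO[Si](C)(C)C(C)(C)C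
F4 | step 5 | (2E,6E)-8-[(tert-butyldimethylsilyl)oxy]-3,7-dimethylocta-2,6-dien-1-ol | OC/C=C(C)/CC/C=C(C)/CO[Si](C)(C)C(C)(C)C
F5 | step 5 | O,C-dilithio derivative of F4 | [Li]OC/C=C(C[Li])/CC/C=C(C)/CO[Si](C)(C)C(C)(C)C
F6 | step 5 | trimethylsilyl ether of F7 (O- and C-silylated) | C[Si](C)(C)OC/C=C(C[Si](C)(C)C)/CC/C=C(C)/CO[Si](C)(C)C(C)(C)C
F7 | step 5 | (2Z,6E)-8-[(tert-butyldimethylsilyl)oxy]-7-methyl-3-[(trimethylsilyl)methyl]octa-2,6-dien-1-ol | OC/C=C(C[Si](C)(C)C)/CC/C=C(C)/CO[Si](C)(C)C(C)(C)C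
F8 | step 5 | tert-butyl{[(2E,6Z)-8-bromo-2-methyl-6-[(trimethylsilyl)methyl]octa-2,6-dien-1-yl]oxy}dimethylsilane | BrC/C=C(C[Si](C)(C)C)/CC/C=C(C)/CO[Si](C)(C)C(C)(C)C
F9 | step 5 | methyl (2Z,6Z,10E)-12-[(tert-butyldimethylsilyl)oxy]-3,11-dimethyl-7-[(trimethylsilyl)methyl]dodeca-2,6,10-trienoate | COC(=O)/C=C(C)\CC/C=C(C[Si](C)(C)C)/CC/C=C(C)/CO[Si](C)(C)C(C)(C)C
F10 | step 5 | methyl (2Z,6Z,10E)-12-hydroxy-3,11-dimethyl-7-[(trimethylsilyl)methyl]dodeca-2,6,10-trienoate | COC(=O)/C=C(C)\CC/C=C(C[Si](C)(C)C)/CC/C=C(C)/CO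
F11 | step 5 | methyl (2Z,6Z,10E)-12-bromo-3,11-dimethyl-7-[(trimethylsilyl)methyl]dodeca-2,6,10-trienoate | COC(=O)/C=C(C)\CC/C=C(C[Si](C)(C)C)/CC/C=C(C)/CBr
F12 | step 7 | trimethyl{(5Z,9E)-10-methyl-11-[2-(2-methylprop-1-en-1-yl)-1,3-dithian-2-yl]-6-[(trimethylsilyl)methyl]undeca-5,9-dien-1-yn-1-yl}silane | C[Si](C)(C)C#CCC/C=C(C[Si](C)(C)C)/CC/C=C(C)/CC1(C=C(C)C)SCCCS1
F13 | step 7 | 2-{(2E,6Z)-2-methyl-6-[(trimethylsilyl)methyl]undeca-2,6-dien-10-yn-1-yl}-2-(2-methylprop-1-en-1-yl)-1,3-dithiane | C#CCC/C=C(C[Si](C)(C)C)/CC/C=C(C)/CC1(C=C(C)C)SCCCS1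
F14 | step 7 | lithium acetylide of F13 | [Li]C#CCC/C=C(C[Si](C)(C)C)/CC/C=C(C)/CC1(C=C(C)C)SCCCS1
F15 | step 7 | methyl (6Z,10E)-11-methyl-12-[2-(2-methylprop-1-en-1-yl)-1,3-dithian-2-yl]-7-[(trimethylsilyl)methyl]dodeca-6,10-dien-2-ynoate | COC(=O)C#CCC/C=C(C[Si](C)(C)C)/CC/C=C(C)/CC1(C=C(C)C)SCCCS1
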